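**Retrosynthetic overview**

1. Last bond: side-chain CH2 to the ring A carbinol carbon, by SmI2 Barbier addition of a tricyclic primary iodide (rings B, C, D) to (R)-4-bromo-3,3-dimethylcyclohexanone.
2. Lactone ring D and the CH2I group come together from a tetrahydrofuran-bridged bromo acid (Pinnick oxidation, then Me3SiI ether-to-lactone switch).
3. Key step: cyclopentane ring B, the quaternary carbon and the ring C bromide arise from a bromonium-triggered ring-contractive semipinacol 1,2-shift of a decalin allylic alcohol.
4. The decalin (ring C and the six-membered precursor of ring B, formed together) comes from an intramolecular Diels–Alder reaction of a 2-silyloxydiene onto a butenolide built from α-angelica lactone, acrolein and methyl vinyl ketone.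
5. The ring A ketone comes from a cation–alkyne cyclisation of an enantiopure bromohydrin of 6-methylhept-5-en-1-yne. Ring order: butenolide, then C plus pre-B, then B by contraction, then D, then A joined last.

Assumption: the catalyst enantiomers named in steps 4 and 9 are those predicted by the accepted models; if a sense proves opposite, the mirror-image catalyst is used. In step 1 whichever catalyst enantiomer delivers 4 as drawn is taken.

Labels: the core carbons keep decalin locants throughout, also after the contraction (C1 = methyl-bearing carbinol carbon, C4=C4a = alkene, C5 = ring B carbinol, C8 = CH bearing the one-carbon arm, C8a = ring-fusion CH).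

**Route**

Step 1
Reactants: 1 5-methylfuran-2(3H)-one (α-angelica lactone); 2 acrolein
Product: 4 (R)-5-methyl-5-(3-oxopropyl)furan-2(5H)-one, via silyloxyfuran 3 (not isolated)
Conditions: TMSCl, Et3N, Et2O, 0 °C → rt, filter; then 2 (3 equiv), cis-5-benzyl-2-tert-butyl-3-methylimidazolidin-4-one·2,4-dinitrobenzoic acid (20 mol %, enantiomer chosen for the R configuration at C1), CH2Cl2/H2O, −70 °C
Reagents that add atoms: none
Why: Organocatalytic Mukaiyama–Michael addition, in which the silyloxyfuran attacks the acrolein-derived iminium ion through its 5-position and the shielding benzyl group of the chosen catalyst enantiomer together with the usual syn approach sets the oxygenated quaternary centre C1 as R.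

Step 2
Reactants: 4 (R)-5-methyl-5-(3-oxopropyl)furan-2(5H)-one; 5 but-3-en-2-one (methyl vinyl ketone)
Product: 7 (5R)-5-(3-hydroxy-5-oxohept-6-en-1-yl)-5-methylfuran-2(5H)-one, via boron dienolate 6 (not isolated)
Conditions: 5, Bu2BOTf, i-Pr2NEt, CH2Cl2, −78 °C; then 4, −78 → 0 °C; pH 7 buffer/MeOH
Reagents that add atoms: none
Why: Boron-mediated aldol addition of the only possible (methyl-side) enolate of the enone to the aldehyde builds the C4–C4a bond, and the new carbinol centre is left as a mixture because it is removed in step 3.

Step 3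
Reactants: 7 (5R)-5-(3-hydroxy-5-oxohept-6-en-1-yl)-5-methylfuran-2(5H)-one
Product: 10 (1R,8S,8aS)-1-hydroxy-1-methyl-5-oxo-1,2,3,5,6,7,8,8a-octahydronaphthalene-8-carboxylic acid 1,8-lactone, via silyloxydiene 8 (not isolated), via cycloadduct 9 (not isolated)
Conditions: TBSOTf (2.4 equiv), Et3N, CH2Cl2, 0 °C; toluene, 120 °C (sealed); then Bu4NF, THF, 0 °C
Reagents that add atoms: none
Why: Soft enolisation gives a 2-silyloxydiene tied to the butenolide by three carbons, so the intramolecular Diels–Alder reaction can only occur on the lactone face carrying the tether and across the cis ring alkene, which sets C8a (R in 9, S in 10) and C8 (S) from C1 with H-8 and H-8a cis, and fluoride then releases the ketone enolate that expels the β-silyloxy group (E1cB) to install the C4=C4a alkene.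

Step 4
Reactants: 10 tricyclic enone lactone
Product: 12 (1R,5S,8S,8aS)-8-(hydroxymethyl)-1-methyl-1,2,3,5,6,7,8,8a-octahydronaphthalene-1,5-diol, via hydroxy lactone 11 (not isolated)
Conditions: (R)-2-methyl-CBS-oxazaborolidine (20 mol %), catecholborane, toluene, −78 °C; MeOH; then LiBH4, THF, 0 °C → rt
Reagents that add atoms: none
Why: Corey–Bakshi–Shibata reduction adds hydride 1,2 to the enone under reagent control (alkenyl carbon as the large group) to give the 5S alcohol whose hydroxyl is axial and cis to H-8a, and LiBH4 then reduces the lactone to the primary–tertiary diol without touching a stereocentre.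

Step 5
Reactants: 12 triol
Product: 14 (2aS,5S,8aR,8bS)-8a-methyl-2a,3,4,5,7,8,8a,8b-octahydro-2H-naphtho[1,8-bc]furan-5-ol, via monotosylate 13 (not isolated)
Conditions: TsCl (1.1 equiv), pyridine, DMAP (5 mol %), CH2Cl2, 0 → 40 °C
Reagents that add atoms: none
Why: Selective sulfonylation of the primary alcohol is followed by 5-exo-tet intramolecular Williamson etherification by the cis tertiary hydroxyl (the standard cyclodehydration of 1,4-diols), which masks both oxygens as one tetrahydrofuran ring and leaves only the allylic alcohol free, with no stereocentre changed.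

Step 6
Reactants: 14 tetrahydrofuran-bridged decalin allylic alcohol
Product: 15 (1S,3aR,4R,7R,7aS)-4-bromo-7-methyl-7,1-(epoxymethano)octahydro-1H-indene-3a-carbaldehyde
Conditions: N-bromosuccinimide (1.05 equiv), quinuclidine (10 mol %), CH2Cl2, −40 °C
Reagents that add atoms: N-bromosuccinimide, O=C1CCC(=O)N1Br
Why: Proposed new method: a bromonium-triggered ring-contractive semipinacol rearrangement of a fused secondary allylic alcohol, in which the amine-bound Br+ is guided by hydrogen bonding to the axial 5-OH onto the same face of C4 while the C5–C6 ring bond, antiperiplanar on the opposite face, shifts to C4a as C5 becomes the aldehyde (the in-plane C5–H cannot shift), so that ring B (six to five), the quaternary centre C4a (R) and the C4–Br centre (R) are formed in one anti addition; the closest known reaction type is the N-haloamide-induced halogenation/semipinacol rearrangement of tertiary allylic alcohols (ring expansion or acyclic 1,2-shift), which has not been shown for ring contraction of a secondary carbinol.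

Step 7
Reactants: 15 bromo aldehyde
Product: 17 (1S,3aR,4R,7S,7aS)-4-bromo-7-hydroxy-1-(iodomethyl)-7-methyloctahydro-1H-indene-3a-carboxylic acid 3a,7-lactone, via ether acid 16 (not isolated)
Conditions: NaClO2, NaH2PO4, 2-methylbut-2-ene, t-BuOH/H2O, 0 °C → rt; extractive work-up; then Me3SiI (4 equiv), CHCl3, 0 → 50 °C
Reagents that add atoms: sodium chlorite NaClO2, [Na+].[O-]Cl=O; iodotrimethylsilane, C[Si](C)(C)I
Why: Pinnick oxidation gives the neopentyl carboxylic acid, and iodotrimethylsilane then cleaves the tertiary–primary ether so that the C1 cation is captured by the 1,3-cis carboxyl from the face opposite to the departing oxygen (SN1 lactonisation with inversion at C1 to S, the only geometry that closes the bridged γ-lactone) while the primary carbon becomes the iodide (SN2).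

Step 8
Reactants: 18 5-bromo-2-methylpent-2-ene; 19 LiC≡CH·H2NCH2CH2NH2 (lithium acetylide–ethylenediamine complex)
Product: 20 6-methylhept-5-en-1-yne
Conditions: DMSO, 15 °C → rt
Reagents that add atoms: none
Why: SN2 alkylation of the acetylide by the primary bromide.

Step 9
Reactants: 20 6-methylhept-5-en-1-yne
Product: 21 (S)-3-(but-3-yn-1-yl)-2,2-dimethyloxirane
Conditions: ent-Shi ketone (30 mol %), KHSO5 (as 2KHSO5·KHSO4·K2SO4), K2CO3, Bu4NHSO4 (cat.), MeCN/CH2(OMe)2/aq. Na2B4O7 buffer, 0 °C
Reagents that add atoms: potassium peroxymonosulfate KHSO5, [K+].[O-]S(=O)(=O)OO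
Why: Shi epoxidation, in which the chiral dioxirane transfers oxygen to the trisubstituted alkene through a spiro transition state and sets the epoxide CH centre as S while the terminal alkyne is inert.

Step 10
Reactants: 21 (S)-3-(but-3-yn-1-yl)-2,2-dimethyloxirane
Product: 22 (R)-3-bromo-2-methylhept-6-yn-2-ol
Conditions: Li2NiBr4, THF, 0 °C → rt
Reagents that add atoms: dilithium tetrabromonickelate Li2NiBr4, [Li+].[Li+].Br[Ni-2](Br)(Br)Br
Why: Nucleophilic epoxide opening in which bromide attacks the less substituted carbon in an SN2 sense with inversion, giving the secondary bromide as R next to the tertiary alcohol.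

Step 11
Reactants: 22 (R)-3-bromo-2-methylhept-6-yn-2-ol
Product: 24 (R)-4-bromo-3,3-dimethylcyclohexan-1-one, via enol trifluoroacetate 23 (not isolated)
Conditions: CF3CO2H (10 equiv), CH2Cl2, −20 → 0 °C; then K2CO3, MeOH/H2O, 0 °C
Reagents that add atoms: trifluoroacetic acid, OC(=O)C(F)(F)F
Why: Cation–alkyne cyclisation, in which ionisation of the tertiary alcohol gives a bromine-bridged cation that is opened at the tertiary carbon by the terminal alkyne carbon (6-endo) without touching the C–Br stereocentre, and the ring vinyl cation is trapped as the enol trifluoroacetate that is then cleaved to the ketone.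

Step 12
Reactants: 17 iodo lactone; 24 (R)-4-bromo-3,3-dimethylcyclohexan-1-one
Product: 25 target CNP0282702.1
Conditions: 24 (1.5 equiv), SmI2 (2.5 equiv), NiI2 (2 mol %), THF, 0 °C → rt
Reagents that add atoms: none
Why: Samarium Barbier coupling, in which SmI2 with catalytic NiI2 reduces the primary iodide far faster than the two hindered secondary bromides or the lactone, and the organosamarium adds to the ketone from the equatorial side because the axial methyl at C3 blocks the axial path, giving the axial tertiary alcohol cis to the equatorial bromine as in the target.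

**Compound list**

1 | 5-methylfuran-2(3H)-one (α-angelica lactone) | CC1=CCC(=O)O1 | starting material
2 | acrolein (prop-2-enal) | C=CC=O | starting material
3 | trimethyl[(5-methylfuran-2-yl)oxy]silane | Cc1ccc(O[Si](C)(C)C)o1 | intermediate
4 | (R)-5-methyl-5-(3-oxopropyl)furan-2(5H)-one | O=CCC[C@]1(C)C=CC(=O)O1 | intermediate
5 | but-3-en-2-one (methyl vinyl ketone) | CC(=O)C=C | starting material
6 | (buta-1,3-dien-2-yloxy)dibutylborane | C=CC(=C)OB(CCCC)CCCC | intermediate
7 | (5R)-5-(3-hydroxy-5-oxohept-6-en-1-yl)-5-methylfuran-2(5H)-one (both carbinol epimers) | C=CC(=O)CC(O)CC[C@]1(C)C=CC(=O)O1 | intermediate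
8 | (5R)-5-[3,5-bis(tert-butyldimethylsilyloxy)hepta-4,6-dien-1-yl]-5-methylfuran-2(5H)-one (epimers at the silyloxy carbon, enol ether geometry not fixed) | C=CC(O[Si](C)(C)C(C)(C)C)=CC(O[Si](C)(C)C(C)(C)C)CC[C@]1(C)C=CC(=O)O1 | intermediate
9 | Diels–Alder adduct: lactone 10 carrying H at C4a, OTBS at C4 and a C5(OTBS)=C6 silyl enol ether in place of the enone (C1 R, C8 S, C8a R; C4 and C4a mixtures) | O=C1O[C@]2(C)CCC(O[Si](C)(C)C(C)(C)C)C3C(O[Si](C)(C)C(C)(C)C)=CC[C@H]1[C@H]23 | intermediate
10 | (1R,8S,8aS)-1-hydroxy-1-methyl-5-oxo-1,2,3,5,6,7,8,8a-octahydronaphthalene-8-carboxylic acid 1,8-lactone (γ-lactone cis-fused to both carbocycles, C4=C4a enone) | O=C1O[C@]2(C)CCC=C3C(=O)CC[C@H]1[C@H]23 | intermediate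
11 | (1R,5S,8S,8aS)-1,5-dihydroxy-1-methyl-1,2,3,5,6,7,8,8a-octahydronaphthalene-8-carboxylic acid 1,8-lactone | O=C1O[C@]2(C)CCC=C3[C@@H](O)CC[C@H]1[C@H]23 | intermediate
12 | (1R,5S,8S,8aS)-8-(hydroxymethyl)-1-methyl-1,2,3,5,6,7,8,8a-octahydronaphthalene-1,5-diol | OC[C@H]1CC[C@H](O)C2=CCC[C@@](C)(O)[C@@H]12 | intermediate
13 | primary 4-toluenesulfonate of triol 12 | Cc1ccc(cc1)S(=O)(=O)OC[C@H]2CC[C@H](O)C3=CCC[C@@](C)(O)[C@@H]23 | intermediate
14 | (2aS,5S,8aR,8bS)-8a-methyl-2a,3,4,5,7,8,8a,8b-octahydro-2H-naphtho[1,8-bc]furan-5-ol (tetrahydrofuran from O-1 to the C8 CH2 of 12) | C1O[C@]2(C)CCC=C3[C@@H](O)CC[C@H]1[C@H]23 | intermediate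
15 | (1S,3aR,4R,7R,7aS)-4-bromo-7-methyl-7,1-(epoxymethano)octahydro-1H-indene-3a-carbaldehyde (O on C7, CH2 on C1) | C1O[C@]2(C)CC[C@@H](Br)[C@]3(C=O)CC[C@H]1[C@H]23 | intermediate
16 | (1S,3aR,4R,7R,7aS)-4-bromo-7-methyl-7,1-(epoxymethano)octahydro-1H-indene-3a-carboxylic acid | C1O[C@]2(C)CC[C@@H](Br)[C@]3(C(=O)O)CC[C@H]1[C@H]23 | intermediate
17 | (1S,3aR,4R,7S,7aS)-4-bromo-7-hydroxy-1-(iodomethyl)-7-methyloctahydro-1H-indene-3a-carboxylic acid 3a,7-lactone | IC[C@H]1CC[C@@]23C(=O)O[C@@](C)(CC[C@H]2Br)[C@@H]13 | intermediate
18 | 5-bromo-2-methylpent-2-ene | CC(C)=CCCBr | starting material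
19 | lithium acetylide–ethylenediamine complex, LiC≡CH·H2NCH2CH2NH2 | [Li+].[C-]#C.NCCN | starting material
20 | 6-methylhept-5-en-1-yne | CC(C)=CCCC#C | intermediate
21 | (S)-3-(but-3-yn-1-yl)-2,2-dimethyloxirane | CC1(C)O[C@H]1CCC#C | intermediate
22 | (R)-3-bromo-2-methylhept-6-yn-2-ol | CC(C)(O)[C@H](Br)CCC#C | intermediate
23 | (R)-4-bromo-3,3-dimethylcyclohex-1-en-1-yl trifluoroacetate | CC1(C)C=C(OC(=O)C(F)(F)F)CC[C@H]1Br | intermediate
24 | (R)-4-bromo-3,3-dimethylcyclohexan-1-one | CC1(C)CC(=O)CC[C@H]1Br | intermediate
25 | CNP0282702.1 | CC1(C)C[C@](O)(C[C@H]2CC[C@@]34C(=O)O[C@@](C)(CC[C@H]3Br)[C@@H]24)CC[C@H]1Br | target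

**Step count and risks**

Total step count: 12 (steps 1–7 for the core, 8–11 for the ring A ketone, 12 for the coupling). Longest linear sequence: 8 steps (1–7, then 12).

The three steps most likely to fail:

Step 6 (the proposed new ring contraction). The risks are bromonium formation on the wrong face, which leads to an epoxide, and an incomplete 1,2-shift. The fallback uses known chemistry and separates the two events. It sets out from 14: N-bromosuccinimide in THF/H2O at 0 °C gives the trans-diaxial bromohydrin F1 (Br at C4, new tertiary OH at C4a, anti). The resulting 4a,5-diol is then put through a classical pinacol rearrangement (BF3·OEt2, CH2Cl2, −40 °C), in which the anti bromine assists ionisation at C4a and the C5–C6 bond migrates. This comes back to the route at 15.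

Step 11 (cation–alkyne cyclisation). The risks are that the terminal alkyne is a weak π-nucleophile and that the cation eliminates instead. The fallback sets out from 22: hydration of the alkyne (Ph3PAuNTf2 (2 mol %), wet dioxane, 60 °C) gives the methyl ketone F2. Kinetic bis-silylation (LiN(i-Pr)2 (2.2 equiv), TMSCl, THF, −78 °C) gives the bis-silyl enol ether F3. Its terminal silyl enol ether is then alkylated intramolecularly by the tertiary bromine-bridged cation released with TiCl4 in CH2Cl2 at −78 °C (Lewis-acid tert-alkylation of silyl enol ethers). This comes back to the route at 24.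

Step 12 (Barbier coupling). The risks are competing single-electron reduction of the two secondary bromides and ketyl coupling of 24. The fallback sets out from 17 and replaces the one-electron coupling by a preformed polar organometallic: zinc insertion (Zn dust, LiCl, THF, 40 °C) gives the alkylzinc iodide F4, which tolerates the lactone and the bromides. F4 is added to 24 in the presence of MgCl2 in THF at rt, with the same equatorial approach. This comes back to the route at 25.

**Further compounds**

F1 | step 6 | bromohydrin of 14, (2aS,5S,5aS,6R,8aR,8bS)-6-bromo-8a-methyldecahydro-2H-naphtho[1,8-bc]furan-5,5a-diol | C1O[C@]2(C)CC[C@@H](Br)[C@@]3(O)[C@@H](O)CC[C@H]1[C@H]23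
F2 | step 11 | (R)-5-bromo-6-hydroxy-6-methylheptan-2-one | CC(=O)CC[C@@H](Br)C(C)(C)O
F3 | step 11 | (R)-{[5-bromo-6-methyl-6-(trimethylsilyloxy)hept-1-en-2-yl]oxy}trimethylsilane | C=C(O[Si](C)(C)C)CC[C@@H](Br)C(C)(C)O[Si](C)(C)C
F4 | step 12 | alkylzinc iodide of 17 (ZnI in place of I) | I[Zn]C[C@H]1CC[C@@]23C(=O)O[C@@](C)(CC[C@H]2Br)[C@@H]13
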